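**Plan**

1. Retrosynthetic cuts, in order: (a) the two aryl O–H bonds (carried as silyl ethers) and the ring-ketone C=O (carried as its alcohol); (b) the bond between the side-chain carbonyl carbon and its allylic CH2, which splits the target into a C15 δ-lactone and a C12 (E)-allyl chloride used as its allylbarium; (c) the bond from the ring-bound carbinol carbon to the prenyl CH2; (d) the C2=C3 bond of a cis-1,5-dimethylbicyclo[3.3.0]oct-2-ene; (e) the aryl–prenyl bond, back to o-cresol.
2. Enabling feature: on the cis-1,2-dimethylcyclopentane the carbonyl carbon on C1 and the carbonyl carbon of the CH2C(=O) arm on C2 are 1,5-related and on the same face, so the ring ketone, held at the alcohol level, ties the arm's carboxyl into a six-membered lactone (a cyclopenta[c]pyran-3-one ring that is not in the target). The CH2 to be attached is allylic, so it can arrive as a configurationally stable allylmetal.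
3. Forward order: meso bicyclic diketone → meso monoketone → enantioenriched enol silane → ozonolytic opening of one five-membered ring to the cyclopentane aldehyde acid → prenylation and lactonisation. In parallel: o-cresol → ortho-prenylphenol → quinone → silylated hydroquinone → (E)-allylic alcohol → chloride. The halves are joined at the lactone carbonyl; one oxidation and one desilylation finish.
4. Stereochemistry: the cis relation of the two quaternary carbons is the cis fusion of the bicyclo[3.3.0]octane; their absolute configuration (both R in the target) is set in one enantiotopos-selective deprotonation of the meso ketone by a chiral lithium amide. The E alkene is set by SeO2 oxidation of a prenyl group and kept through the allylbarium. Carbinol and hemiketal centres made on the way are uncontrolled and all removed.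

Key step: step 12

Assumption: the bicyclic diketone starting material is taken as the commercial product of the Weiss–Cook condensation of butane-2,3-dione with dimethyl 3-oxopentanedioate.
Assumption: the lithium amide enantiomer that removes the proton leading to the (1S,5R) enol silane is the one used.
Assumption: compounds with a carbinol or hemiketal carbon are carried as epimer mixtures, since these centres become carbonyl carbons in step 13; their SMILES leave those centres undefined.

**Step 1**
Reactants: 1 cis-1,5-dimethylbicyclo[3.3.0]octane-3,7-dione (meso)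
Product: 2 cis-7,7-(2,2-dimethylpropane-1,3-diyldioxy)-1,5-dimethylbicyclo[3.3.0]octan-3-one (mono-ketal)
Conditions: 2,2-dimethylpropane-1,3-diol (1.0 equiv), p-TsOH·H2O (cat.), benzene, reflux, Dean–Stark
Reagents that add atoms: 2,2-dimethylpropane-1,3-diol, OCC(C)(C)CO
Why: Acid-catalysed ketalisation with one equivalent of diol should give the mono-ketal as the main component of a statistical mixture, because the two carbonyl groups are equivalent and remote, with diketone and bis-ketal returned to the step after hydrolysis.

**Step 2**
Reactants: 2 mono-ketal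
Product: 5 cis-(1R,5S)-1,5-dimethylbicyclo[3.3.0]octan-3-one (meso), via hydrazone 3 (not isolated), via ketal 4 (not isolated)
Conditions: N2H4·H2O, KOH, diethylene glycol, 130 → 200 °C; then cool, 3 M aq. HCl, 50 °C
Reagents that add atoms: water, O
Why: Wolff–Kishner reduction (Huang-Minlon procedure) removes the free carbonyl through its hydrazone while the base-stable ketal survives, and acidification of the same flask hydrolyses the ketal to the meso ketone, whose mirror plane through C3 and C7 makes the C2 and C4 methylene groups enantiotopic.

**Step 3**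
Reactants: 5 meso ketone
Product: 6 (1S,5R)-1,5-dimethyl-3-(trimethylsilyloxy)bicyclo[3.3.0]oct-2-ene
Conditions: C2-symmetric bis(1-phenylethyl)amine·HCl (enantiomer as required for 6), n-BuLi (2 equiv), THF, −78 → 0 °C; cool to −100 °C, 5; then TMSCl, −100 → −78 °C
Reagents that add atoms: chlorotrimethylsilane, C[Si](C)(C)Cl
Why: Enantiotopos-differentiating deprotonation of a meso ketone by a C2-symmetric chiral lithium amide in the presence of LiCl, a reaction type with close precedent on cis-bicyclo[3.3.0]octan-3-ones, should remove the exo proton of one of the two enantiotopic α-methylene groups and so fix the absolute configuration of both quaternary carbons at once, the enolate being trapped regiospecifically by silylation.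

**Step 4**
Reactants: 6 enol silane
Product: 8 2-[(1R,2R)-2-formyl-1,2-dimethylcyclopentyl]acetic acid (in equilibrium with its cyclic hydroxy-lactone form), via methoxy hydroperoxide 7 (not isolated)
Conditions: O3, CH2Cl2/MeOH (4:1), −78 °C; then Me2S, −78 → 23 °C; aqueous work-up at pH 3
Reagents that add atoms: ozone, [O-][O+]=O
Why: Ozonolysis of the electron-rich silyl enol ether cleaves the C2=C3 bond of the temporary ring, the silyloxy-bearing carbon emerging as the silyl ester and then the free acid and C2 as the aldehyde after reduction of the methoxy hydroperoxide, so the two cis arms come out differentiated as CHO on one quaternary carbon and CH2CO2H on the other.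

**Step 5**
Reactants: 8 aldehyde acid
Product: 10 (4aR,7aR)-4a,7a-dimethyl-1-(3-methylbut-2-en-1-yl)hexahydrocyclopenta[c]pyran-3(1H)-one (δ-lactone; both epimers at C1), via hydroxy acid 9 (not isolated)
Conditions: BaI2, Li, biphenyl, THF, 23 °C (active Ba); 1-chloro-3-methylbut-2-ene, −78 °C; 8 (0.4 equiv), THF, −78 °C; then 1 M aq. HCl, 23 °C
Reagents that add atoms: 1-chloro-3-methylbut-2-ene (prenyl chloride), CC(C)=CCCl
Why: Prenylbarium chloride adds to aldehydes through its CH2 terminus (α-selective carbonyl allylation of allylbarium reagents), a preference reinforced here by the neopentyl, non-enolisable aldehyde; the first equivalent is spent on the carboxylic acid, the new carbinol centre is uncontrolled and is erased in step 13, and acidification closes the δ-lactone, helped by the two quaternary ring atoms (Thorpe–Ingold effect).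

**Step 6**
Reactants: 11 2-methylphenol (o-cresol)
Product: 12 2-methyl-6-(3-methylbut-2-en-1-yl)phenol
Conditions: NaH, toluene, 0 °C; 1-bromo-3-methylbut-2-ene, 0 → 23 °C
Reagents that add atoms: 1-bromo-3-methylbut-2-ene (prenyl bromide), CC(C)=CCBr
Why: Alkylation of a sodium phenoxide in a non-polar solvent, where the oxygen is tied up in the ion-pair aggregate, should take place at the only free ortho carbon (ortho C-prenylation of phenoxides), with the O-prenyl ether and the para isomer as separable minor products.

**Step 7**
Reactants: 12 prenylphenol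
Product: 13 2-methyl-6-(3-methylbut-2-en-1-yl)cyclohexa-2,5-diene-1,4-dione
Conditions: O2 (1 atm), [N,N'-ethylenebis(salicylideneiminato)]cobalt, Co(C16H14N2O2) (10 mol %), DMF, 23 °C
Reagents that add atoms: dioxygen, O=O
Why: Cobalt–salen catalysed aerobic oxidation of 2,6-dialkylphenols gives the para-benzoquinones, the two ortho substituents blocking ortho coupling and DMF disfavouring diphenoquinone formation, and it should leave the trisubstituted alkene untouched.

**Step 8**
Reactants: 13 quinone
Product: 14 2-methyl-6-(3-methylbut-2-en-1-yl)benzene-1,4-diol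
Conditions: Na2S2O4, EtOAc/H2O, 23 °C, argon
Reagents that add atoms: none
Why: Dithionite reduction of a benzoquinone to the hydroquinone is fast and selective and does not touch the prenyl alkene.

**Step 9**
Reactants: 14 hydroquinone
Product: 15 1,4-bis(tert-butyldimethylsilyloxy)-2-methyl-6-(3-methylbut-2-en-1-yl)benzene
Conditions: TBSCl (3 equiv), imidazole, DMF, 45 °C
Reagents that add atoms: tert-butylchlorodimethylsilane, CC(C)(C)[Si](C)(C)Cl
Why: Imidazole-mediated silylation protects both phenols (the flanked one needing gentle warming) as aryl silyl ethers that should tolerate the oxidation, chlorination and organobarium steps and come off with fluoride at the end.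

**Step 10**
Reactants: 15 bis-silyl ether
Product: 16 (E)-4-[2,5-bis(tert-butyldimethylsilyloxy)-3-methylphenyl]-2-methylbut-2-en-1-ol
Conditions: SeO2 (0.3 equiv), t-BuOOH (3 equiv), salicylic acid (cat.), CH2Cl2, 0 → 23 °C
Reagents that add atoms: selenium dioxide, O=[Se]=O (oxygen donor, turned over); tert-butyl hydroperoxide, CC(C)(C)OO (terminal oxidant)
Why: Catalytic SeO2 allylic oxidation (ene reaction followed by [2,3]-sigmatropic shift) of a prenyl group attacks the methyl group trans to the chain and should give the (E)-2-methylalk-2-en-1-ol selectively, which fixes the geometry of the trisubstituted alkene of the target.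

**Step 11**
Reactants: 16 (E)-allylic alcohol
Product: 17 (E)-1-chloro-4-[2,5-bis(tert-butyldimethylsilyloxy)-3-methylphenyl]-2-methylbut-2-ene
Conditions: PPh3, CCl4, 60 °C
Reagents that add atoms: tetrachloromethane, ClC(Cl)(Cl)Cl
Why: Appel chlorination converts primary allylic alcohols into the chlorides by SN2 displacement of the oxyphosphonium group without allylic transposition or loss of alkene geometry.

**Step 12**
Reactants: 17 (E)-allylic chloride; 10 δ-lactone
Product: 19 (4aR,7aR)-3-{(E)-4-[2,5-bis(tert-butyldimethylsilyloxy)-3-methylphenyl]-2-methylbut-2-en-1-yl}-4a,7a-dimethyl-1-(3-methylbut-2-en-1-yl)octahydrocyclopenta[c]pyran-3-ol (cyclic hemiketal; epimers at C1 and C3), via allylbarium chloride 18 (not isolated)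
Conditions: BaI2, Li, biphenyl, THF, 23 °C (active Ba); 17, −78 °C, 30 min; 10 (0.9 equiv), THF, −78 °C; AcOH in THF, −78 °C
Reagents that add atoms: none
Why: Proposed new method: insertion of active barium into the allylic C–Cl bond of 17 at −78 °C gives the σ-bonded (E)-allylbarium chloride 18, which is configurationally stable at that temperature and should attack the lactone carbonyl of 10 with its barium-bearing CH2 carbon, as allylbarium reagents do with aldehydes, ketones and CO2, to give a barium hemiketalate that stays closed as a six-membered ring until the cold acetic acid quench. The closest known reaction types are the α-selective, geometry-retentive carbonyl allylation and carboxylation of allylbarium reagents and the mono-addition of allylmagnesium halides to δ-lactones that stops at the lactol stage; what is new is a lactone as the acyl partner of an allylbarium. No ring is closed, since the oxacyclohexane ring of the lactone is carried through as the hemiketal, and the only new stereocentre, the hemiketal carbon C3, forms without control and reverts to a ketone carbon on ring opening in step 13. The step needs CH2 (α) and not CH (γ) attack, retention of the E geometry and mono-addition: the first two rest on the barium counter-ion at −78 °C, the third on the cyclic tetrahedral intermediate, which the two quaternary ring atoms and the cis ring fusion hold closed and which keeps the nascent β,γ-unsaturated ketone masked from the basic reagent, so that neither a second addition nor enolisation with double-bond migration should occur. In this one event two halves of similar size are joined, the side-chain ketone appears at its final oxidation level and the E-trisubstituted alkene arrives intact.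

**Step 13**
Reactants: 19 hemiketal
Product: 21 1-[(1R,2R)-2-{(E)-6-[2,5-bis(tert-butyldimethylsilyloxy)-3-methylphenyl]-4-methyl-2-oxohex-4-en-1-yl}-1,2-dimethylcyclopentyl]-4-methylpent-3-en-1-one, via hydroxy ketone 20 (not isolated)
Conditions: Dess–Martin periodinane (2 equiv), NaHCO3, CH2Cl2, 0 → 23 °C
Reagents that add atoms: none
Why: The hemiketal is in equilibrium with its open δ-hydroxy ketone, whose hindered homoallylic secondary alcohol is oxidised by the Dess–Martin reagent under buffered, near-neutral conditions, the standard way to reach β,γ-unsaturated ketones without migration of the double bond into conjugation or aldol closure of the 1,5-diketone.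

**Step 14**
Reactants: 21 bis-silyl diketone
Product: 22 1-[(1R,2R)-2-[(E)-6-(2,5-dihydroxy-3-methylphenyl)-4-methyl-2-oxohex-4-en-1-yl]-1,2-dimethylcyclopentyl]-4-methylpent-3-en-1-one (target)
Conditions: Bu4NF/AcOH (1:1, 3 equiv), THF, 0 °C, argon; work-up with aq. Na2S2O4
Reagents that add atoms: none
Why: Fluoride cleaves the two aryl silyl ethers, and buffering with acetic acid keeps the medium from turning basic, so that the two β,γ-unsaturated ketones, the 1,5-diketone and the air-sensitive hydroquinone should survive.

**Compound list**

1 | cis-1,5-dimethylbicyclo[3.3.0]octane-3,7-dione (meso) | O=C1C[C@]2(C)CC(=O)C[C@]2(C)C1 | starting material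
2 | cis-7,7-(2,2-dimethylpropane-1,3-diyldioxy)-1,5-dimethylbicyclo[3.3.0]octan-3-one | O=C1C[C@]2(C)CC3(OCC(C)(C)CO3)C[C@]2(C)C1 | intermediate
3 | hydrazone of 2 | NN=C1C[C@]2(C)CC3(OCC(C)(C)CO3)C[C@]2(C)C1 | intermediate (not isolated)
4 | cis-3,3-(2,2-dimethylpropane-1,3-diyldioxy)-1,5-dimethylbicyclo[3.3.0]octane | CC1(C)COC2(OC1)C[C@]1(C)CCC[C@]1(C)C2 | intermediate (not isolated)
5 | cis-(1R,5S)-1,5-dimethylbicyclo[3.3.0]octan-3-one (meso) | O=C1C[C@]2(C)CCC[C@]2(C)C1 | intermediate
6 | (1S,5R)-1,5-dimethyl-3-(trimethylsilyloxy)bicyclo[3.3.0]oct-2-ene | C[Si](C)(C)OC1=C[C@]2(C)CCC[C@]2(C)C1 | intermediate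
7 | trimethylsilyl 2-[(1R,2R)-2-(hydroperoxy(methoxy)methyl)-1,2-dimethylcyclopentyl]acetate | COC(OO)[C@]1(C)CCC[C@]1(C)CC(=O)O[Si](C)(C)C | intermediate (not isolated)
8 | 2-[(1R,2R)-2-formyl-1,2-dimethylcyclopentyl]acetic acid | O=C[C@]1(C)CCC[C@]1(C)CC(=O)O | intermediate
9 | 2-[(1R,2R)-2-(1-hydroxy-4-methylpent-3-en-1-yl)-1,2-dimethylcyclopentyl]acetic acid | CC(C)=CCC(O)[C@]1(C)CCC[C@]1(C)CC(=O)O | intermediate (not isolated)
10 | (4aR,7aR)-4a,7a-dimethyl-1-(3-methylbut-2-en-1-yl)hexahydrocyclopenta[c]pyran-3(1H)-one | CC(C)=CCC2[C@]1(C)CCC[C@]1(C)CC(=O)O2 | intermediate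
11 | 2-methylphenol | Cc1ccccc1O | starting material
12 | 2-methyl-6-(3-methylbut-2-en-1-yl)phenol | CC(C)=CCc1cccc(C)c1O | intermediate
13 | 2-methyl-6-(3-methylbut-2-en-1-yl)cyclohexa-2,5-diene-1,4-dione | CC(C)=CCC1=CC(=O)C=C(C)C1=O | intermediate
14 | 2-methyl-6-(3-methylbut-2-en-1-yl)benzene-1,4-diol | CC(C)=CCc1cc(O)cc(C)c1O | intermediate
15 | 1,4-bis(tert-butyldimethylsilyloxy)-2-methyl-6-(3-methylbut-2-en-1-yl)benzene | CC(C)=CCc1cc(O[Si](C)(C)C(C)(C)C)cc(C)c1O[Si](C)(C)C(C)(C)C | intermediate
16 | (E)-4-[2,5-bis(tert-butyldimethylsilyloxy)-3-methylphenyl]-2-methylbut-2-en-1-ol | OC/C(C)=C/Cc1cc(O[Si](C)(C)C(C)(C)C)cc(C)c1O[Si](C)(C)C(C)(C)C | intermediate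
17 | (E)-1-chloro-4-[2,5-bis(tert-butyldimethylsilyloxy)-3-methylphenyl]-2-methylbut-2-ene | ClC/C(C)=C/Cc1cc(O[Si](C)(C)C(C)(C)C)cc(C)c1O[Si](C)(C)C(C)(C)C | intermediate
18 | {(E)-4-[2,5-bis(tert-butyldimethylsilyloxy)-3-methylphenyl]-2-methylbut-2-en-1-yl}barium chloride | Cl[Ba]C/C(C)=C/Cc1cc(O[Si](C)(C)C(C)(C)C)cc(C)c1O[Si](C)(C)C(C)(C)C | intermediate (not isolated)
19 | (4aR,7aR)-3-{(E)-4-[2,5-bis(tert-butyldimethylsilyloxy)-3-methylphenyl]-2-methylbut-2-en-1-yl}-4a,7a-dimethyl-1-(3-methylbut-2-en-1-yl)octahydrocyclopenta[c]pyran-3-ol | CC(C)=CCC2[C@]1(C)CCC[C@]1(C)CC(O)(C/C(C)=C/Cc1cc(O[Si](C)(C)C(C)(C)C)cc(C)c1O[Si](C)(C)C(C)(C)C)O2 | intermediate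
20 | (E)-6-[2,5-bis(tert-butyldimethylsilyloxy)-3-methylphenyl]-1-[(1R,2R)-2-(1-hydroxy-4-methylpent-3-en-1-yl)-1,2-dimethylcyclopentyl]-4-methylhex-4-en-2-one | CC(C)=CCC(O)[C@]1(C)CCC[C@]1(C)CC(=O)C/C(C)=C/Cc1cc(O[Si](C)(C)C(C)(C)C)cc(C)c1O[Si](C)(C)C(C)(C)C | intermediate (not isolated)
21 | 1-[(1R,2R)-2-{(E)-6-[2,5-bis(tert-butyldimethylsilyloxy)-3-methylphenyl]-4-methyl-2-oxohex-4-en-1-yl}-1,2-dimethylcyclopentyl]-4-methylpent-3-en-1-one | CC(C)=CCC(=O)[C@]1(C)CCC[C@]1(C)CC(=O)C/C(C)=C/Cc1cc(O[Si](C)(C)C(C)(C)C)cc(C)c1O[Si](C)(C)C(C)(C)C | intermediate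
22 | 1-[(1R,2R)-2-[(E)-6-(2,5-dihydroxy-3-methylphenyl)-4-methyl-2-oxohex-4-en-1-yl]-1,2-dimethylcyclopentyl]-4-methylpent-3-en-1-one | CC(C)=CCC(=O)[C@]1(C)CCC[C@]1(C)CC(=O)C/C(C)=C/Cc1cc(O)cc(C)c1O | target

**Step count and risks**

Total step count: 14. Longest linear sequence: 9 steps (steps 6–14, from 11); the other branch is 8 steps (steps 1–5 and 12–14, from 1).

Steps most likely to fail:

1. Step 12 (Proposed new method). What may go wrong: attack of the allylbarium through its substituted CH terminus; loss of alkene geometry if the reagent warms; deprotonation of the lactone α-methylene, or proton transfer from the benzylic-allylic CH2 of another molecule, in place of addition; opening of the hemiketalate followed by a second addition. Fallback with known chemistry (Corey–Seebach dithiane umpolung, the polarity of the two halves reversed): it sets out from 10. Reduction with i-Bu2AlH (CH2Cl2, −78 °C) gives the lactol F1. Propane-1,3-dithiol and BF3·OEt2 (CH2Cl2, −20 °C) open it to the hydroxy dithiane F2. Double deprotonation with n-BuLi (2.2 equiv, THF, −30 °C) and SN2 alkylation of the 2-lithio-1,3-dithiane with chloride 17 (−78 → 0 °C), which can neither transpose the allyl unit nor change its geometry, give the alkylated dithiane F3. Hydrolysis with MeI and CaCO3 in aqueous MeCN (40 °C) releases the ketone, which closes to hemiketal 19, where the route is rejoined.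

2. Step 3. What may go wrong: poor discrimination between the two enantiotopic methylene groups, or sluggish deprotonation next to the quaternary carbons, leading to low enantiomeric purity that later steps cannot correct. Fallback (resolution in place of asymmetric deprotonation): it sets out from 5. LiN(i-Pr)2 and TMSCl (THF, −78 °C) give the racemic silyl enol ether F4. Ozonolysis as in step 4 gives the racemic aldehyde acid F5. Fractional crystallisation with quinine or quinidine, each a tertiary amine that cannot form an imine with the aldehyde, should give the salt F6 of the (1R,2R)-acid; the alkaloid that makes this salt the less soluble one would be used. Acidification with aq. HCl returns the route to 8.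

3. Step 5. What may go wrong: incomplete addition because the barium carboxylate of 8 is poorly soluble at −78 °C, or competing attack through the tertiary carbon of the prenyl reagent at this very hindered aldehyde. Fallback (allylation then olefin cross-metathesis): it sets out from 8. Barbier allylation with allyl bromide and In in THF/H2O (23 °C), which tolerates the free acid and has no regiochemical issue, gives the hydroxy acid F7. Acidification closes it to the allyl lactone F8. Cross-metathesis with 2-methylbut-2-ene and the second-generation Grubbs catalyst RuCl2(=CHPh)(PCy3)(C21H26N2) (CH2Cl2, 40 °C) turns the allyl group into the prenyl group and returns the route to 10.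

**Further compounds**

F1 | step 12 | (4aR,7aR)-4a,7a-dimethyl-1-(3-methylbut-2-en-1-yl)octahydrocyclopenta[c]pyran-3-ol (lactol, epimers) | CC(C)=CCC2[C@]1(C)CCC[C@]1(C)CC(O)O2
F2 | step 12 | 1-[(1R,2R)-2-(1,3-dithian-2-ylmethyl)-1,2-dimethylcyclopentyl]-4-methylpent-3-en-1-ol | CC(C)=CCC(O)[C@]1(C)CCC[C@]1(C)CC1SCCCS1
F3 | step 12 | 1-[(1R,2R)-2-({2-[(E)-4-[2,5-bis(tert-butyldimethylsilyloxy)-3-methylphenyl]-2-methylbut-2-en-1-yl]-1,3-dithian-2-yl}methyl)-1,2-dimethylcyclopentyl]-4-methylpent-3-en-1-ol | CC(C)=CCC(O)[C@]1(C)CCC[C@]1(C)CC1(C/C(C)=C/Cc2cc(O[Si](C)(C)C(C)(C)C)cc(C)c2O[Si](C)(C)C(C)(C)C)SCCCS1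
F4 | step 3 | racemic cis-1,5-dimethyl-3-(trimethylsilyloxy)bicyclo[3.3.0]oct-2-ene (both enantiomers) | C[Si](C)(C)OC1=C[C@]2(C)CCC[C@]2(C)C1.C[Si](C)(C)OC1=C[C@@]2(C)CCC[C@@]2(C)C1
F5 | step 3 | racemic cis-2-(2-formyl-1,2-dimethylcyclopentyl)acetic acid (both enantiomers) | O=C[C@]1(C)CCC[C@]1(C)CC(=O)O.O=C[C@@]1(C)CCC[C@@]1(C)CC(=O)O
F6 | step 3 | quininium or quinidinium 2-[(1R,2R)-2-formyl-1,2-dimethylcyclopentyl]acetate (stereochemistry of the alkaloid not drawn) | O=C[C@]1(C)CCC[C@]1(C)CC(=O)[O-].COC1=CC2=C(C=CN=C2C=C1)C(C3CC4CC[NH+]3CC4C=C)O
F7 | step 5 | 2-[(1R,2R)-2-(1-hydroxybut-3-en-1-yl)-1,2-dimethylcyclopentyl]acetic acid | C=CCC(O)[C@]1(C)CCC[C@]1(C)CC(=O)O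
F8 | step 5 | (4aR,7aR)-1-allyl-4a,7a-dimethylhexahydrocyclopenta[c]pyran-3(1H)-one | C=CCC2[C@]1(C)CCC[C@]1(C)CC(=O)O2
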